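**Plan**

- Retrosynthetic cuts, in order: the ring B O–Si bond; the C=C of the C8 prenyl group (back to an allyl group); the O1–C2 bond of the pyran (back to a prenyl group on C4a beside a free C8a–OH); the ring A C5'–prenyl bond; the ring A C3'–allyl bond (back to the 4'-O-allyl ether); the aryl–acyl bond between resorcinol and the C6–C3 acid.
- Forward: rings A and B are joined first by acylation; ring A is then O-allylated, the allyl group is moved to C3' by Claisen shift, and C5' is prenylated. The pyran, the only ring that is made, closes in step 6. The C8 allyl group becomes prenyl only afterwards, so a single prenyl group is present when the oxidant acts; desilylation ends the route.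
- Enabling feature: the 2,2-dimethyl-2H-pyran (O1, C2, C3, C4, C4a, C8a) fused to ring A is a 3-methylbut-2-enyl group on C4a plus the phenolic oxygen on C8a, less two hydrogens. Dehydrogenation to an ortho-quinone methide therefore lets O1–C2 form by oxa-6π electrocyclisation.
- Stereochemistry: the target has no stereocentre and no configurational alkene (C3=C4 is cis by ring constraint), so only regio- and chemoselectivity have to be controlled.

Key step: step 6

Remark: primed locants (1'–6') denote ring A of the open dihydrochalcones and unprimed ones ring B; from step 6 on chromene numbering is used (C5' = C4a, C4' = C8a, C3' = C8, C2' = C7, C1' = C6).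

**Route**

Step 1
Reactants: 1 resorcinol; 2 3-(4-hydroxyphenyl)propanoic acid
Product: 3 2',4,4'-trihydroxydihydrochalcone [1-(2,4-dihydroxyphenyl)-3-(4-hydroxyphenyl)propan-1-one]
Conditions: BF3·OEt2 (neat, as medium), 90 °C; aq. NaOAc work-up
Reagents that add atoms: none
Why: Friedel–Crafts (Nencki-type) acylation with the free acid in BF3·OEt2 should attack resorcinol at C4, ortho/para to both hydroxyls, while the far less activated ring of 2 does not compete and the ortho-hydroxy ketone, held as a boron chelate, resists a second acylation.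

Step 2
Reactants: 3 2',4,4'-trihydroxydihydrochalcone; 4 allyl bromide
Product: 5 4'-allyloxy-2',4-dihydroxydihydrochalcone [1-(4-allyloxy-2-hydroxyphenyl)-3-(4-hydroxyphenyl)propan-1-one]
Conditions: allyl bromide (1.05 equiv), K2CO3 (1.1 equiv), acetone, reflux
Reagents that add atoms: allyl bromide (4), C=CCBr
Why: Williamson etherification under limiting base should select the 4'-OH, which is para to the ketone and roughly two pKa units more acidic than the ring B phenol, while the 2'-OH is tied up in the hydrogen bond to the carbonyl.

Step 3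
Reactants: 5 4'-allyloxy-2',4-dihydroxydihydrochalcone
Product: 6 4'-allyloxy-2'-hydroxy-4-(tert-butyldimethylsilyloxy)dihydrochalcone
Conditions: TBSCl (1.1 equiv), imidazole, DMF, rt
Reagents that add atoms: tert-butyldimethylsilyl chloride (TBSCl), CC(C)(C)[Si](C)(C)Cl
Why: Imidazole-promoted silylation should cap the only unhindered free phenol (ring B), since the chelated 2'-OH is not silylated under these mild conditions.

Step 4
Reactants: 6 4'-allyloxy-2'-hydroxy-4-(tert-butyldimethylsilyloxy)dihydrochalcone
Product: 8 3'-allyl-2',4'-dihydroxy-4-(tert-butyldimethylsilyloxy)dihydrochalcone, via ortho-dienone 7 (not isolated)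
Conditions: N,N-diethylaniline, 200 °C, Ar
Reagents that add atoms: none
Why: Aromatic Claisen rearrangement ([3,3] shift, then enolisation of dienone 7) of 4-allyloxy-2-hydroxyaryl ketones is known to favour the position between the two oxygens (C3'), because the chelated hydroxy ketone fixes more double-bond character in C3'–C4'; the aryl silyl ether is thermally stable in the basic solvent.

Step 5
Reactants: 8 3'-allyl-2',4'-dihydroxy-4-(tert-butyldimethylsilyloxy)dihydrochalcone; 9 2-methylbut-3-en-2-ol
Product: 10 3'-allyl-2',4'-dihydroxy-5'-(3-methylbut-2-enyl)-4-(tert-butyldimethylsilyloxy)dihydrochalcone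
Conditions: 2-methylbut-3-en-2-ol (2–3 equiv), BF3·OEt2 (0.5 equiv), 1,4-dioxane, rt
Reagents that add atoms: 2-methylbut-3-en-2-ol (9), C=CC(C)(C)O
Why: Friedel–Crafts alkylation by the dimethylallyl cation from the tertiary allylic alcohol should occur through its unhindered primary terminus at C5', the only free ring A position ortho/para to the two hydroxyls now that C3' is blocked, with dioxane tempering the Lewis acid so that the silyl ether and allyl group persist.

Step 6
Reactants: 10 3'-allyl-2',4'-dihydroxy-5'-(3-methylbut-2-enyl)-4-(tert-butyldimethylsilyloxy)dihydrochalcone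
Product: 12 1-(8-allyl-7-hydroxy-2,2-dimethyl-2H-chromen-6-yl)-3-[4-(tert-butyldimethylsilyloxy)phenyl]propan-1-one, via ortho-quinone methide 11 (not isolated)
Conditions: DDQ (1.1 equiv), benzene, 80 °C
Reagents that add atoms: none
Why: DDQ, as a charge-transfer complex with the electron-rich ring A, should abstract hydride from the benzylic CH2 of the C5' prenyl group, and loss of the 4'-OH proton then gives ortho-quinone methide 11, a 1-oxatriene (O=C4'–C5'=CH–CH=CMe2). This oxatriene should close by thermal disrotatory oxa-6π electrocyclisation, forming O1–C2, restoring the aromaticity of ring A and giving the six-membered 2,2-dimethyl-2H-pyran. The closest known reaction type is the DDQ oxidative cyclisation of ortho-(3-methylbut-2-enyl)phenols to 2,2-dimethyl-2H-chromenes. No stereocentre arises, since C2 carries two methyl groups and the C3=C4 alkene is cis by ring constraint. The step needs chemoselectivity among three benzylic positions: the prenyl CH2 gives a cation delocalised onto a tertiary allylic terminus whereas the allyl CH2 would give only a primary/secondary allyl cation, and the ring B silyl ether removes the free para-phenol that would open a para-quinone methide path at Cβ of the chain. It also needs regioselective closure, which is fixed because C6' bears hydrogen, so the 4'-oxygen is the only phenolic oxygen ortho to the prenyl group and only the linear chromene can form; about one equivalent of DDQ limits over-oxidation.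

Step 7
Reactants: 12 1-(8-allyl-7-hydroxy-2,2-dimethyl-2H-chromen-6-yl)-3-[4-(tert-butyldimethylsilyloxy)phenyl]propan-1-one; 13 2-methylbut-2-ene
Product: 14 1-[7-hydroxy-2,2-dimethyl-8-(3-methylbut-2-enyl)-2H-chromen-6-yl]-3-[4-(tert-butyldimethylsilyloxy)phenyl]propan-1-one
Conditions: second-generation Grubbs catalyst RuCl2(H2IMes)(PCy3)(=CHPh) (5 mol %), 2-methylbut-2-ene (large excess)/CH2Cl2, 40 °C, sealed tube
Reagents that add atoms: 2-methylbut-2-ene (13), CC=C(C)C
Why: Olefin cross-metathesis of the terminal allyl alkene with excess 2-methylbut-2-ene should cap it as the trisubstituted prenyl alkene, which does not re-enter the cycle, while the chromene C3=C4 alkene, cis-disubstituted, aryl-conjugated and next to the quaternary C2, is expected to stay inert.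

Step 8
Reactants: 14 1-[7-hydroxy-2,2-dimethyl-8-(3-methylbut-2-enyl)-2H-chromen-6-yl]-3-[4-(tert-butyldimethylsilyloxy)phenyl]propan-1-one
Product: 15 1-[7-hydroxy-2,2-dimethyl-8-(3-methylbut-2-enyl)-2H-chromen-6-yl]-3-(4-hydroxyphenyl)propan-1-one (target, CNP0163015.0)
Conditions: Bu4NF (1.2 equiv), AcOH (1.2 equiv), THF, 0 °C
Reagents that add atoms: none
Why: Fluoride-induced cleavage of the aryl O–Si bond, driven by Si–F bond formation and buffered with acetic acid so that the phenol is released without exposing the chromene and hydroxy ketone to free phenoxide or base, should give the target.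

**Compound list**

1 | resorcinol | Oc1cccc(O)c1 | starting material
2 | 3-(4-hydroxyphenyl)propanoic acid | O=C(O)CCc1ccc(O)cc1 | starting material
3 | 2',4,4'-trihydroxydihydrochalcone | O=C(CCc1ccc(O)cc1)c1ccc(O)cc1O | intermediate
4 | allyl bromide | C=CCBr | starting material
5 | 4'-allyloxy-2',4-dihydroxydihydrochalcone | C=CCOc1ccc(C(=O)CCc2ccc(O)cc2)c(O)c1 | intermediate
6 | 4'-allyloxy-2'-hydroxy-4-(tert-butyldimethylsilyloxy)dihydrochalcone | C=CCOc1ccc(C(=O)CCc2ccc(O[Si](C)(C)C(C)(C)C)cc2)c(O)c1 | intermediate
7 | ortho-dienone from the [3,3] shift (C3' sp3 bearing H and allyl, C4' keto; racemic, not isolated) | C=CCC1C(=O)C=CC(C(=O)CCc2ccc(O[Si](C)(C)C(C)(C)C)cc2)=C1O | intermediate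
8 | 3'-allyl-2',4'-dihydroxy-4-(tert-butyldimethylsilyloxy)dihydrochalcone | C=CCc1c(O)ccc(C(=O)CCc2ccc(O[Si](C)(C)C(C)(C)C)cc2)c1O | intermediate
9 | 2-methylbut-3-en-2-ol | C=CC(C)(C)O | starting material
10 | 3'-allyl-2',4'-dihydroxy-5'-(3-methylbut-2-enyl)-4-(tert-butyldimethylsilyloxy)dihydrochalcone | C=CCc1c(O)c(CC=C(C)C)cc(C(=O)CCc2ccc(O[Si](C)(C)C(C)(C)C)cc2)c1O | intermediate
11 | ortho-quinone methide (C4' keto, exocyclic C5'=CH–CH=CMe2 with the vinyl group syn to the carbonyl; not isolated) | C=CCC1=C(O)C(C(=O)CCc2ccc(O[Si](C)(C)C(C)(C)C)cc2)=C/C(=C/C=C(C)C)C1=O | intermediate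
12 | 1-(8-allyl-7-hydroxy-2,2-dimethyl-2H-chromen-6-yl)-3-[4-(tert-butyldimethylsilyloxy)phenyl]propan-1-one | C=CCc1c(O)c(C(=O)CCc2ccc(O[Si](C)(C)C(C)(C)C)cc2)cc2c1OC(C)(C)C=C2 | intermediate
13 | 2-methylbut-2-ene | CC=C(C)C | starting material
14 | 1-[7-hydroxy-2,2-dimethyl-8-(3-methylbut-2-enyl)-2H-chromen-6-yl]-3-[4-(tert-butyldimethylsilyloxy)phenyl]propan-1-one | CC(C)=CCc1c(O)c(C(=O)CCc2ccc(O[Si](C)(C)C(C)(C)C)cc2)cc2c1OC(C)(C)C=C2 | intermediate
15 | 1-[7-hydroxy-2,2-dimethyl-8-(3-methylbut-2-enyl)-2H-chromen-6-yl]-3-(4-hydroxyphenyl)propan-1-one | CC(C)=CCc1c(O)c(C(=O)CCc2ccc(O)cc2)cc2c1OC(C)(C)C=C2 | target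

**Totals**

Total step count: 8. Longest linear sequence: 8 steps (from 1 or 2 to 15).

**Steps most likely to fail, riskiest first**

Step 5 (C5' prenylation). The Lewis-acid alkylation may stall at low conversion, and the acid may cyclise the new ortho-prenylphenol to a 2,2-dimethylchroman, alkylate ring B or oxygen, or loosen the silyl ether. The fallback replaces electrophilic substitution by a sigmatropic delivery of the prenyl group and sets out from 8. The 4'-OH, the only non-chelated phenol, would be alkylated with 3-chloro-3-methylbut-1-yne (DBU, CuCl2 cat., MeCN, 0 °C) to the 4'-O-(2-methylbut-3-yn-2-yl) ether F1. Semi-hydrogenation of the alkyne (H2, Pd/CaCO3 poisoned with Pb(OAc)2, quinoline, EtOAc, rt) should give the 4'-O-(2-methylbut-3-en-2-yl) ether F2. Heating F2 (N,N-diethylaniline, 130 °C) should trigger an aromatic Claisen shift with allylic inversion; because C3' is blocked, the shift goes to C5' through the 5'-prenyl dienone F3 (not isolated), whose enolisation returns the route at 10.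

Step 6 (DDQ cyclisation). Hydride abstraction may also occur at the allyl CH2 or at Cβ of the chain, and the electron-rich chromene may be oxidised further or trapped by the reduced quinone. The fallback forms the same O1–C2 bond by electrophilic cyclisation and elimination in place of hydride abstraction, and sets out from 10. PhSeCl (1.0 equiv, CH2Cl2, −78 °C) should add to the more electron-rich trisubstituted prenyl alkene, and the 4'-oxygen should open the seleniranium ion at the tertiary carbon (6-endo) to give the racemic 3-(phenylselanyl)-2,2-dimethylchroman F4. Oxidation with H2O2 (THF, 0 °C to rt) should give the selenoxide F5 (not isolated), which can only eliminate syn towards C4 and so returns the route at 12.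

Step 2 (selective 4'-O-allylation). Discrimination between the 4'-OH and the ring B phenol may be incomplete, leading to over-allylation or ring B etherification. The fallback moves the selection from alkylation to deprotection, sets out from 3 and replaces steps 2 and 3. Both non-chelated phenols would be silylated (TBSCl 2.2 equiv, imidazole, DMF, rt) to the 4,4'-bis(tert-butyldimethylsilyl) ether F6. The 4'-O–Si bond, whose phenoxide is stabilised by the para carbonyl, should be cleaved selectively (K2CO3 cat., MeOH, 0 °C) to the ring B mono-silyl ether F7. Allylation of its single free non-chelated phenol (allyl bromide, K2CO3, acetone, reflux) returns the route at 6.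

**Further compounds**

F1 | step 5 | 1-[3-allyl-2-hydroxy-4-(2-methylbut-3-yn-2-yloxy)phenyl]-3-[4-(tert-butyldimethylsilyloxy)phenyl]propan-1-one | C#CC(C)(C)Oc1ccc(C(=O)CCc2ccc(O[Si](C)(C)C(C)(C)C)cc2)c(O)c1CC=C
F2 | step 5 | 1-[3-allyl-2-hydroxy-4-(2-methylbut-3-en-2-yloxy)phenyl]-3-[4-(tert-butyldimethylsilyloxy)phenyl]propan-1-one | C=CC(C)(C)Oc1ccc(C(=O)CCc2ccc(O[Si](C)(C)C(C)(C)C)cc2)c(O)c1CC=C
F3 | step 5 | 5'-prenyl ortho-dienone (C5' sp3 bearing H and 3-methylbut-2-enyl, C4' keto; racemic, not isolated) | C=CCC1=C(O)C(C(=O)CCc2ccc(O[Si](C)(C)C(C)(C)C)cc2)=CC(CC=C(C)C)C1=O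
F4 | step 6 | 1-[8-allyl-7-hydroxy-2,2-dimethyl-3-(phenylselanyl)chroman-6-yl]-3-[4-(tert-butyldimethylsilyloxy)phenyl]propan-1-one (racemic) | C=CCc1c(O)c(C(=O)CCc2ccc(O[Si](C)(C)C(C)(C)C)cc2)cc2c1OC(C)(C)C(C2)[Se]c1ccccc1
F5 | step 6 | selenoxide of F4 (mixture of diastereomers, not isolated) | C=CCc1c(O)c(C(=O)CCc2ccc(O[Si](C)(C)C(C)(C)C)cc2)cc2c1OC(C)(C)C(C2)[Se](=O)c1ccccc1
F6 | step 2 | 2'-hydroxy-4,4'-bis(tert-butyldimethylsilyloxy)dihydrochalcone | CC(C)(C)[Si](C)(C)Oc1ccc(CCC(=O)c2ccc(O[Si](C)(C)C(C)(C)C)cc2O)cc1
F7 | step 2 | 2',4'-dihydroxy-4-(tert-butyldimethylsilyloxy)dihydrochalcone | CC(C)(C)[Si](C)(C)Oc1ccc(CCC(=O)c2ccc(O)cc2O)cc1
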